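(Its constants were chosen freely; the rest is arithmetic.)

A shift chemist lays out the charges below, and two colleagues argue over which one ends richest in target.

    substrate → target (k1 = 0.0031 min⁻¹)
    target → over-reaction product (k2 = 0.013 min⁻¹)
    substrate + target → 2 target (k3 = 0.71 M⁻¹ min⁻¹)
    substrate ⇌ dormant form (K4 = 1.5, k4 = 0.14 min⁻¹)

| flask | substrate | time |
|---|---|---|
| noon | 0.040 M | 6.0 h |
| midnight | 0.060 M | 6.0 h |
| autumn | 0.10 M | 6.0 h |
| dawn | 0.15 M | 6.0 h |

- [target] at the end for noon, midnight, autumn, dawn, in this order
- the shape of the row from first to last (falls, then rises / falls all the way / rises all the way / hardly changes / rises, then falls)

- "hardly changes" means that all values lie within two and a half points (for a concentration: within two and a half percent of the largest)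
- run time (noon): 6.0 h

I reckon with one number, the gain: the rate at which target makes more of itself by step 3, divided by the rate at which that target is lost by step 2, which comes to k3 times free substrate over k2. Target cancels, but free substrate stays in the gain, so the gain sinks as substrate is used, and I reckon it at the opening of each flask. Step 3 is then pseudo-first-order in target, and above one each target replaces itself before it is lost. Step 1 feeds target besides, uncounted here.

The first chemist counts the dormant form. Its forward step has a half-life of 0.083 h, forward rate by itself, far shorter than the run, so she treats the pool as equilibrated from the start, with 40.0% of the charge free. The opening gain 0.874 for the flask called noon is below one. Midnight opens at 1.31, autumn at 2.18 and dawn at 3.28.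

The second chemist calls the dormant form a side pocket and counts the whole charge as free. Noon then opens at 2.18, above one, and dawn at 8.19. Target's half-life by step 2 in noon is 0.89 h, short against the run, so he expects an early flare and a long decay, with the row starting downward from noon.

I side with her on the gains, but my reckoning stops there: it says where growth can begin, not what stands at the end. Her forecast reads 0.0039 M, 0.006 M, 0.0082 M and 0.0075 M, a row that rises, then falls, because “autocatalysis barely beats the loss of target at low loading but flares early at high loading”.

The simulation gives 0.00389 M, 0.00631 M, 0.00873 M and 0.00820 M, a row that rises, then falls, so the first chemist's view stands. The row turns at a charge of 0.11 M, where the opening gain reads 2.37, between autumn's and dawn's. The second chemist's view has its region in a flask whose step 4 has no rate: there the row falls, then rises, and noon, opening at his gain of 2.18, ends at 0.00229 M.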